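**Plan**

1. Ring numbering: C1 = O-vanilloyl carbinol, C2=C3(Me) (E), C4 = free carbinol (S), C5, C6=C7(Me) (Z), C8–C10, C11 = CMe2.
2. Cuts: (a) the vanillate C(=O)–O bond at C1; (b) the ring bond C1–C11; (c) in the open chain, C7–CH3 with C6–H (carbometalation of a C6≡C7 alkyne), C7–C8 (acetylide alkylation), C4–C5 (propargylation) and C2=C3 (Wittig).
3. Enabling feature: in the only ring, the quaternary CMe2 carbon C11 sits directly on the allylic carbinol C1. C11 is the Markovnikov carbon of an isopropenyl group and C1 the carbonyl carbon of an E-enal, so two acceptor-type carbons of a plain C15 trienal are joined after polarity reversal of the alkene (hydrogen-atom transfer, chromium capture); ring, quaternary carbon and C1 carbinol arise together.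
4. Forward order: C5 enal (Wittig) → propargylation (C4) → alkyne alkylation → methylmagnesiation (Z-C6=C7) → desilylation, oxidation, silylation → ring closure C1–C11 → esterification → desilylation.
5. Stereochemistry: C4 (S) from phosphoric-acid-catalysed propargylboration; E-C2=C3 from the stabilised ylide; Z-C6=C7 from alkoxide-directed syn-carbomagnesiation; C1 (R) from C4 during ring closure (allylic-strain model), retained on acylation.

Key step: step 9

Remark (assumption): the sense of induction in step 2 is taken over from aryl and alkenyl aldehydes ((R)-catalyst attacks the Re face), so the (S)-catalyst is specified for the Si face; it is to be confirmed on 6 by chiral HPLC. Open-chain compounds are numbered from the oxygenated C1 end, as in the ring.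

**Step 1**
Reactants: 1 (tert-butyldimethylsilyloxy)acetaldehyde; 2 2-(triphenylphosphoranylidene)propanal
Product: 3 (E)-4-[(tert-butyldimethylsilyl)oxy]-2-methylbut-2-enal
Conditions: toluene, 90 °C
Reagents that add atoms: none
Why: Wittig olefination with a stabilised formyl ylide attacks only the unhindered aldehyde 1 and should give the E-trisubstituted enal.

**Step 2**
Reactants: 3; 4 allenylboronic acid pinacol ester
Product: 6 (2E,4S)-1-[(tert-butyldimethylsilyl)oxy]-3-methylhept-2-en-6-yn-4-ol, via pinacol borate ester 5 (not isolated)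
Conditions: (S)-3,3'-bis(2,4,6-triisopropylphenyl)-1,1'-binaphthyl-2,2'-diyl hydrogen phosphate (10 mol %), 4 Å MS, toluene, 0 °C to rt; then aq. NaHCO3
Reagents that add atoms: none
Why: Chiral-phosphoric-acid-catalysed propargylboration (SE2' addition through a closed six-membered transition state) in which the catalyst, hydrogen-bonded to a boronate oxygen and the formyl C–H, should direct attack to the Si face and set C4 as S.

**Step 3**
Reactants: 7 4-methylpent-4-en-1-ol
Product: 8 5-iodo-2-methylpent-1-ene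
Conditions: PPh3, I2, imidazole, CH2Cl2, 0 °C to rt
Reagents that add atoms: iodine, II
Why: Appel-type iodination of a primary alcohol by SN2 displacement of the alkoxyphosphonium group; the 1,1-disubstituted alkene is inert.

**Step 4**
Reactants: 6; 8
Product: 10 (2E,4S)-1-[(tert-butyldimethylsilyl)oxy]-3,11-dimethyldodeca-2,11-dien-6-yn-4-ol, via dilithio alkoxide acetylide 9 (not isolated)
Conditions: n-BuLi (2.1 equiv), THF, −78 to −20 °C; DMPU, 8, −20 °C to rt; then H2O
Reagents that add atoms: n-butyllithium, [Li]CCCC (lithium carried only in 9)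
Why: Acetylide alkylation (SN2) of the alkoxide–acetylide dianion with a primary iodide occurs at carbon, far faster than O-alkylation of the lithium alkoxide, and leaves C4 untouched.

**Step 5**
Reactants: 10
Product: 12 (2E,4S,6Z)-1-[(tert-butyldimethylsilyl)oxy]-3,7,11-trimethyldodeca-2,6,11-trien-4-ol, via alkenylmagnesium bromide 11 (not isolated)
Conditions: Fe(acac)3 (15 mol %), dppe (15 mol %), MeMgBr (5 equiv), THF, −20 to 0 °C; then H2O
Reagents that add atoms: methylmagnesium bromide, C[Mg]Br
Why: Iron-catalysed alkoxide-directed syn-carbomagnesiation of a homopropargylic alcohol should place methyl on the distal carbon C7 and magnesium on C6 (five-membered chelate), so protonation gives the Z-trisubstituted alkene.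

**Step 6**
Reactants: 12
Product: 13 (2E,4S,6Z)-3,7,11-trimethyldodeca-2,6,11-triene-1,4-diol
Conditions: TBAF, THF, 0 °C to rt
Reagents that add atoms: none
Why: Fluoride-mediated cleavage of the primary silyl ether; no other group is fluoride-sensitive.

**Step 7**
Reactants: 13
Product: 14 (2E,4S,6Z)-4-hydroxy-3,7,11-trimethyldodeca-2,6,11-trienal
Conditions: TEMPO (10 mol %), PhI(OAc)2, CH2Cl2, rt
Reagents that add atoms: none
Why: Oxoammonium (TEMPO/PhI(OAc)2) oxidation is much faster for the primary allylic alcohol than for the hindered secondary one and stops at the aldehyde, with the E geometry kept.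

**Step 8**
Reactants: 14
Product: 15 (2E,4S,6Z)-3,7,11-trimethyl-4-[(triethylsilyl)oxy]dodeca-2,6,11-trienal
Conditions: TESOTf, 2,6-lutidine, CH2Cl2, −78 °C
Reagents that add atoms: triethylsilyl trifluoromethanesulfonate, CC[Si](CC)(CC)OS(=O)(=O)C(F)(F)F
Why: Silylation of the secondary allylic alcohol with a silyl triflate and a hindered base is fast at low temperature and tolerates the enal.

**Step 9**
Reactants: 15
Product: 19 (1R,2E,4S,6Z)-3,7,11,11-tetramethyl-4-[(triethylsilyl)oxy]cycloundeca-2,6-dien-1-ol, via tertiary alkylchromium dichloride 16 (not isolated), via chromium alkoxide 17 (not isolated), via phenylsilyl ether 18 (not isolated)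
Conditions: Co(salen) [N,N'-bis(3,5-di-tert-butylsalicylidene)-1,2-cyclohexanediaminocobalt, divalent cobalt] (20 mol %), 1-fluoro-2,4,6-trimethylpyridinium tetrafluoroborate (30 mol %), CrCl3 (50 mol %), PhSiH3 (2 equiv), THF, slow addition of 15 (final 2 mM), rt; then aq. NaHCO3/MeOH
Reagents that add atoms: phenylsilane, [SiH3]c1ccccc1 (silicon carried only in 18); CrCl3, Cl[Cr](Cl)Cl (chromium carried only in 16 and 17)
Why: Proposed new method: a trivalent cobalt hydride (cobalt catalyst, N-fluoropyridinium salt, PhSiH3) transfers a hydrogen atom to the CH2 end of the isopropenyl group; the tertiary C11 radical is held by cobalt and passed on to trivalent chromium as alkylchromium 16, which adds to the enal carbonyl (17), after which chlorosilane from the cobalt cycle silylates the alkoxide (18, chromium set free) and work-up gives 19. The closest known reaction type is the intermolecular cobalt/chromium hydrogen-atom-transfer coupling of unactivated olefins with aldehydes, which joins the branched olefin carbon to the carbonyl carbon, together with Nozaki–Hiyama–Kishi macrocyclisations of organochromium reagents; the ring-forming version on an enal is the new part. The eleven-membered carbocycle closes in the 11-exo-trig mode (C11 onto C1 with the C=O bond outside the ring), aided by the turn at the Z-C6=C7 bond and by slow addition of 15 to the catalysts. C1 is controlled by the C4 stereocentre: in the s-trans enal with C4–H eclipsing the C2=C3 bond (least allylic strain) the chain leaves C4 on the face opposite to the OSiEt3 group, so C11 reaches the Si face of C1=O and the 1R configuration should result. The step needs hydrogen-atom transfer to the isopropenyl group only (the one unhindered 1,1-disubstituted alkene; the other two are trisubstituted, one of them electron-poor), metal capture of the radical ahead of 6-endo attack on C6=C7 (catalyst concentrations kept at the level of the intermolecular reaction) and 1,2- over 1,4-addition (organochromium character, fully substituted β-carbon C3).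

**Step 10**
Reactants: 20 vanillic acid (4-hydroxy-3-methoxybenzoic acid)
Product: 22 4-[(tert-butyldimethylsilyl)oxy]-3-methoxybenzoic acid, via bis-silyl derivative 21 (not isolated)
Conditions: TBSCl (2.5 equiv), imidazole, DMF, rt; then AcOH/THF/H2O, rt
Reagents that add atoms: tert-butyldimethylsilyl chloride, CC(C)(C)[Si](C)(C)Cl
Why: Exhaustive silylation followed by selective solvolysis of the labile silyl ester, which leaves the aryl silyl ether in place.

**Step 11**
Reactants: 19; 22
Product: 24 (1R,2E,4S,6Z)-3,7,11,11-tetramethyl-4-[(triethylsilyl)oxy]cycloundeca-2,6-dien-1-yl 4-[(tert-butyldimethylsilyl)oxy]-3-methoxybenzoate, via mixed anhydride 23 (not isolated)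
Conditions: 2,4,6-trichlorobenzoyl chloride, Et3N, THF, rt; then 19, DMAP, toluene, rt to 60 °C
Reagents that add atoms: 2,4,6-trichlorobenzoyl chloride, O=C(Cl)c1c(Cl)cc(Cl)cc1Cl (carried only in 23)
Why: Yamaguchi esterification, in which DMAP attacks the less hindered vanilloyl carbonyl of the mixed anhydride and the acylpyridinium acylates the hindered neopentylic alcohol at oxygen, so C1 keeps its configuration.

**Step 12**
Reactants: 24
Product: 25 (1R,2E,4S,6Z)-4-hydroxy-3,7,11,11-tetramethylcycloundeca-2,6-dien-1-yl 4-hydroxy-3-methoxybenzoate (target)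
Conditions: TBAF, AcOH, THF, 0 °C to rt
Reagents that add atoms: none
Why: Fluoride cleaves the aryl and the secondary silyl ether, and the acetic acid buffer should protect the ester from cleavage or migration and the allylic positions from transposition.

**Compound list**

1 | (tert-butyldimethylsilyloxy)acetaldehyde | O=CCO[Si](C)(C)C(C)(C)C | starting material
2 | 2-(triphenylphosphoranylidene)propanal | CC(C=O)=P(c1ccccc1)(c1ccccc1)c1ccccc1 | starting material
3 | (E)-4-[(tert-butyldimethylsilyl)oxy]-2-methylbut-2-enal | O=C/C(C)=C/CO[Si](C)(C)C(C)(C)C | intermediate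
4 | allenylboronic acid pinacol ester (4,4,5,5-tetramethyl-2-(propa-1,2-dienyl)-1,3,2-dioxaborolane) | C=C=CB1OC(C)(C)C(C)(C)O1 | starting material
5 | pinacol borate ester of 6 (O–B(pin) at C4) | C#CC[C@H](OB1OC(C)(C)C(C)(C)O1)/C(C)=C/CO[Si](C)(C)C(C)(C)C | intermediate (not isolated)
6 | (2E,4S)-1-[(tert-butyldimethylsilyl)oxy]-3-methylhept-2-en-6-yn-4-ol | C#CC[C@H](O)/C(C)=C/CO[Si](C)(C)C(C)(C)C | intermediate
7 | 4-methylpent-4-en-1-ol | C=C(C)CCCO | starting material
8 | 5-iodo-2-methylpent-1-ene | C=C(C)CCCI | intermediate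
9 | dilithio derivative of 6 (lithium alkoxide at C4, lithium acetylide at C7) | [Li]C#CC[C@H](O[Li])/C(C)=C/CO[Si](C)(C)C(C)(C)C | intermediate (not isolated)
10 | (2E,4S)-1-[(tert-butyldimethylsilyl)oxy]-3,11-dimethyldodeca-2,11-dien-6-yn-4-ol | C=C(C)CCCC#CC[C@H](O)/C(C)=C/CO[Si](C)(C)C(C)(C)C | intermediate
11 | (2E,4S,6E)-6-(bromomagnesio) bromomagnesium alkoxide of 12 (Mg on C6 cis to the C7 methyl) | C=C(C)CCC/C(C)=C(/[Mg]Br)C[C@H](O[Mg]Br)/C(C)=C/CO[Si](C)(C)C(C)(C)C | intermediate (not isolated)
12 | (2E,4S,6Z)-1-[(tert-butyldimethylsilyl)oxy]-3,7,11-trimethyldodeca-2,6,11-trien-4-ol | C=C(C)CCC/C(C)=C\C[C@H](O)/C(C)=C/CO[Si](C)(C)C(C)(C)C | intermediate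
13 | (2E,4S,6Z)-3,7,11-trimethyldodeca-2,6,11-triene-1,4-diol | C=C(C)CCC/C(C)=C\C[C@H](O)/C(C)=C/CO | intermediate
14 | (2E,4S,6Z)-4-hydroxy-3,7,11-trimethyldodeca-2,6,11-trienal | C=C(C)CCC/C(C)=C\C[C@H](O)/C(C)=C/C=O | intermediate
15 | (2E,4S,6Z)-3,7,11-trimethyl-4-[(triethylsilyl)oxy]dodeca-2,6,11-trienal | C=C(C)CCC/C(C)=C\C[C@H](O[Si](CC)(CC)CC)/C(C)=C/C=O | intermediate
16 | tertiary alkylchromium dichloride (CrCl2 on C11 of the hydrogenated chain of 15) | Cl[Cr](Cl)C(C)(C)CCC/C(C)=C\C[C@H](O[Si](CC)(CC)CC)/C(C)=C/C=O | intermediate (not isolated)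
17 | dichlorochromium alkoxide of 19 | Cl[Cr](Cl)O[C@@H]1/C=C(\C)[C@@H](O[Si](CC)(CC)CC)C/C=C(/C)CCCC1(C)C | intermediate (not isolated)
18 | phenylsilyl ether of 19 | c1ccccc1[SiH2]O[C@@H]1/C=C(\C)[C@@H](O[Si](CC)(CC)CC)C/C=C(/C)CCCC1(C)C | intermediate (not isolated)
19 | (1R,2E,4S,6Z)-3,7,11,11-tetramethyl-4-[(triethylsilyl)oxy]cycloundeca-2,6-dien-1-ol | O[C@@H]1/C=C(\C)[C@@H](O[Si](CC)(CC)CC)C/C=C(/C)CCCC1(C)C | intermediate
20 | vanillic acid | COc1cc(C(=O)O)ccc1O | starting material
21 | tert-butyldimethylsilyl 4-[(tert-butyldimethylsilyl)oxy]-3-methoxybenzoate | COc1cc(C(=O)O[Si](C)(C)C(C)(C)C)ccc1O[Si](C)(C)C(C)(C)C | intermediate (not isolated)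
22 | 4-[(tert-butyldimethylsilyl)oxy]-3-methoxybenzoic acid | COc1cc(C(=O)O)ccc1O[Si](C)(C)C(C)(C)C | intermediate
23 | 4-[(tert-butyldimethylsilyl)oxy]-3-methoxybenzoic 2,4,6-trichlorobenzoic anhydride | COc1cc(C(=O)OC(=O)c2c(Cl)cc(Cl)cc2Cl)ccc1O[Si](C)(C)C(C)(C)C | intermediate (not isolated)
24 | (1R,2E,4S,6Z)-3,7,11,11-tetramethyl-4-[(triethylsilyl)oxy]cycloundeca-2,6-dien-1-yl 4-[(tert-butyldimethylsilyl)oxy]-3-methoxybenzoate | COc1cc(C(=O)O[C@@H]2/C=C(\C)[C@@H](O[Si](CC)(CC)CC)C/C=C(/C)CCCC2(C)C)ccc1O[Si](C)(C)C(C)(C)C | intermediate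
25 | (1R,2E,4S,6Z)-4-hydroxy-3,7,11,11-tetramethylcycloundeca-2,6-dien-1-yl 4-hydroxy-3-methoxybenzoate | COc1cc(C(=O)O[C@@H]2/C=C(\C)[C@@H](O)C/C=C(/C)CCCC2(C)C)ccc1O | target

**Step count and risks**

Total steps: 12. Longest linear sequence: 10 (steps 1, 2, 4, 5, 6, 7, 8, 9, 11, 12); steps 3 and 10 are side branches.

Steps most likely to fail:

1. Step 9 (Proposed new method). What may go wrong: the tertiary radical may be lost by back-transfer of hydrogen (isomerisation of the isopropenyl group), by reduction, or by 6-endo attack on C6=C7 before it reaches chromium; alkyl transfer to chromium may be too slow at the dilution an eleven-membered ring needs; the closure may show poor facial selectivity at C1. Fallback (known reactions only; C1–C11 is made intermolecularly under reagent control and the ring is closed at C9–C10): from 6, copper-catalysed allylation of the alkyne terminus (allyl bromide, CuI, K2CO3, NaI, DMF) would give the skipped enyne (2E,4S)-1-[(tert-butyldimethylsilyl)oxy]-3-methyldeca-2,9-dien-6-yn-4-ol F1. Methylmagnesiation as in step 5 would give (2E,4S,6Z)-1-[(tert-butyldimethylsilyl)oxy]-3,7-dimethyldeca-2,6,9-trien-4-ol F2. The operations of steps 6 to 8 would give (2E,4S,6Z)-3,7-dimethyldeca-2,6,9-triene-1,4-diol F3, (2E,4S,6Z)-4-hydroxy-3,7-dimethyldeca-2,6,9-trienal F4 and (2E,4S,6Z)-3,7-dimethyl-4-[(triethylsilyl)oxy]deca-2,6,9-trienal F5. Reverse prenylation of F5 with B-(3-methylbut-2-enyl)diisopinocampheylborane (the antipode that attacks the Si face, expected to be the (−)-Ipc2B reagent from (+)-α-pinene by analogy with the parent allyl reagent; Et2O, −78 °C; then NaOH/H2O2) would form the C1–C11 bond, the quaternary carbon and the 1R centre in (4R,5E,7S,9Z)-3,3,6,10-tetramethyl-7-[(triethylsilyl)oxy]trideca-1,5,9,12-tetraen-4-ol F6. Ring-closing metathesis (second-generation Grubbs catalyst, CH2Cl2, 40 °C, 1 mM) would give (1R,2E,4S,6Z)-3,7,11,11-tetramethyl-4-[(triethylsilyl)oxy]cycloundeca-2,6,9-trien-1-ol F7. Diimide (2-nitrobenzenesulfonohydrazide, Et3N, CH2Cl2, rt) should saturate only the disubstituted C9=C10 bond and return to the route at 19.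

2. Step 5. What may go wrong: methyl delivery to C6 instead of C7 (loss of alkoxide direction), incomplete conversion, or iron-catalysed substitution of the allylic silyl ether. Fallback (Z geometry taken from a ring, not from a carbometalation): from 6, C-methylation of the dianion (n-BuLi, 2 equiv; MeI) would give (2E,4S)-1-[(tert-butyldimethylsilyl)oxy]-3-methyloct-2-en-6-yn-4-ol F8. Silylation with 1,1,3,3-tetramethyldisilazane would give (2E,4S)-1-[(tert-butyldimethylsilyl)oxy]-4-[(dimethylsilyl)oxy]-3-methyloct-2-en-6-yne F9. Ruthenium-catalysed intramolecular anti-hydrosilylation in the endo mode ([Cp*Ru(MeCN)3]PF6, CH2Cl2, 0 °C) would give the six-membered siloxane (6S)-6-[(E)-4-[(tert-butyldimethylsilyl)oxy]but-2-en-2-yl]-2,2,3-trimethyl-5,6-dihydro-2H-1,2-oxasiline F10, with silicon on C7 cis to C5. Iododesilylation with retention (N-iodosuccinimide, hexafluoroisopropanol, 0 °C; then K2CO3, MeOH) would give (2E,4S,6Z)-1-[(tert-butyldimethylsilyl)oxy]-7-iodo-3-methylocta-2,6-dien-4-ol F11. Negishi coupling of F11 with (4-methylpent-4-en-1-yl)zinc iodide F12 (from 8, Zn, LiCl, THF; Pd(dppf)Cl2, THF, rt) would return to the route at 12.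

3. Step 2. What may go wrong: insufficient or reversed facial selectivity with the α-branched enal, or acid-induced loss of the allylic silyl ether.

**Further compounds**

F1 | step 9 | (2E,4S)-1-[(tert-butyldimethylsilyl)oxy]-3-methyldeca-2,9-dien-6-yn-4-ol | C=CCC#CC[C@H](O)/C(C)=C/CO[Si](C)(C)C(C)(C)C
F2 | step 9 | (2E,4S,6Z)-1-[(tert-butyldimethylsilyl)oxy]-3,7-dimethyldeca-2,6,9-trien-4-ol | C=CC/C(C)=C\C[C@H](O)/C(C)=C/CO[Si](C)(C)C(C)(C)C
F3 | step 9 | (2E,4S,6Z)-3,7-dimethyldeca-2,6,9-triene-1,4-diol | C=CC/C(C)=C\C[C@H](O)/C(C)=C/CO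
F4 | step 9 | (2E,4S,6Z)-4-hydroxy-3,7-dimethyldeca-2,6,9-trienal | C=CC/C(C)=C\C[C@H](O)/C(C)=C/C=O
F5 | step 9 | (2E,4S,6Z)-3,7-dimethyl-4-[(triethylsilyl)oxy]deca-2,6,9-trienal | C=CC/C(C)=C\C[C@H](O[Si](CC)(CC)CC)/C(C)=C/C=O
F6 | step 9 | (4R,5E,7S,9Z)-3,3,6,10-tetramethyl-7-[(triethylsilyl)oxy]trideca-1,5,9,12-tetraen-4-ol | C=CC/C(C)=C\C[C@H](O[Si](CC)(CC)CC)/C(C)=C/[C@@H](O)C(C)(C)C=C
F7 | step 9 | (1R,2E,4S,6Z)-3,7,11,11-tetramethyl-4-[(triethylsilyl)oxy]cycloundeca-2,6,9-trien-1-ol (C9=C10 geometry open) | O[C@@H]1/C=C(\C)[C@@H](O[Si](CC)(CC)CC)C/C=C(/C)CC=CC1(C)C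
F8 | step 5 | (2E,4S)-1-[(tert-butyldimethylsilyl)oxy]-3-methyloct-2-en-6-yn-4-ol | CC#CC[C@H](O)/C(C)=C/CO[Si](C)(C)C(C)(C)C
F9 | step 5 | (2E,4S)-1-[(tert-butyldimethylsilyl)oxy]-4-[(dimethylsilyl)oxy]-3-methyloct-2-en-6-yne | CC#CC[C@H](O[SiH](C)C)/C(C)=C/CO[Si](C)(C)C(C)(C)C
F10 | step 5 | (6S)-6-[(E)-4-[(tert-butyldimethylsilyl)oxy]but-2-en-2-yl]-2,2,3-trimethyl-5,6-dihydro-2H-1,2-oxasiline | CC1=CC[C@H](O[Si]1(C)C)/C(C)=C/CO[Si](C)(C)C(C)(C)C
F11 | step 5 | (2E,4S,6Z)-1-[(tert-butyldimethylsilyl)oxy]-7-iodo-3-methylocta-2,6-dien-4-ol | C/C(I)=C/C[C@H](O)/C(C)=C/CO[Si](C)(C)C(C)(C)C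
F12 | step 5 | (4-methylpent-4-en-1-yl)zinc iodide | C=C(C)CCC[Zn]I
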